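**Plan**
- Retrosynthesis: the last operations only unmask oxygen (two methyl enol ethers on ring B, two aryl silyl ethers on ring A) and raise a benzylic carbinol to the isobutyryl ketone. Ring A is then cut through the two bonds to the alkyne carbons and the re-closing ring bond, back to a 3-siloxycyclobutenone that carries ring B on its C4 methylene, plus a siloxyalkyne.
- The cyclobutenone is cut by a ketene/siloxyalkyne [2+2] disconnection to a ring B propanoic acid, and that acid at the ring B–CH2 bond (Negishi coupling) to an α-iodo dienone.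
- Forward order: ring B first, from 2,4-dimethoxytoluene (Birch reduction, C-acylation, C-prenylation to the quaternary carbon, bis-allylic oxidation); then the side chain; then the four-membered ring; ring A last, built directly on the bridge carbon.
- Stereochemistry: the only stereocentre of the target is the ring B quaternary carbon (S). Its two ring arms differ only by a remote methyl group, so no face-selective prenylation can be relied on; it is secured by resolution of the racemic dienone on a chiral phase and checked by X-ray analysis of the iodo dienone. It has no enolisable hydrogen and is carried unchanged.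
- The carbinol carbon of the branched alkyne and C4 of the cyclobutenone are transient and are used as mixtures of epimers.

Key step: step 14

Remark: ring B of the target is drawn as one enol tautomer of a 2-acyl-2-prenylcyclohexane-1,3,5-trione; all such tautomers are taken as the same compound.
Remark: the two transient centres are left undefined in the SMILES because steps 14 and 16 destroy them.
Remark on names: "ring B unit" stands for the (3S)-2,4-dimethoxy-5-methyl-3-(3-methylbut-2-en-1-yl)-3-(2-methylpropanoyl)-6-oxocyclohexa-1,4-dien-1-yl group.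

**Step 1**
Reactants: 1 prenyl bromide (1-bromo-3-methylbut-2-ene); 2 ethynylmagnesium bromide (HC≡CMgBr)
Product: 3 5-methylhex-4-en-1-yne
Conditions: CuCl (5 mol %), THF, 0 °C to rt
Reagents that add atoms: none
Why: Coupling of an alkynyl Grignard reagent with an allylic bromide under catalysis by monovalent copper should go mainly at the primary carbon and give the skipped enyne, which is purified by distillation.

**Step 2**
Reactants: 3 5-methylhex-4-en-1-yne
Product: 6 triisopropyl[(5-methylhex-4-en-1-yn-1-yl)oxy]silane, via lithium acetylide 4 (not isolated), via lithium ynolate 5 (not isolated)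
Conditions: LiN(SiMe3)2 (2.1 equiv), THF, −78 °C; t-BuOOH, −78 to 0 °C; i-Pr3SiOTf, −78 to 0 °C
Reagents that add atoms: tert-butyl hydroperoxide, CC(C)(C)OO; triisopropylsilyl trifluoromethanesulfonate, CC(C)[Si](OS(=O)(=O)C(F)(F)F)(C(C)C)C(C)C
Why: Julia oxidation of the lithium acetylide by lithium tert-butyl peroxide should give the ynolate, which the bulky silyl triflate captures on oxygen as a storable siloxyalkyne.

**Step 3**
Reactants: 7 4-methylpent-1-yn-3-ol (racemic)
Product: 8 triethyl[(4-methylpent-1-yn-3-yl)oxy]silane (racemic)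
Conditions: Et3SiCl, imidazole, CH2Cl2, 0 °C to rt
Reagents that add atoms: chlorotriethylsilane, CC[Si](Cl)(CC)CC
Why: Standard silylation of a secondary alcohol masks the hydroxyl that would otherwise quench ynolates and ketenes, and triethylsilyl is chosen because it can later be removed in the presence of aryl triisopropylsilyl ethers.

**Step 4**
Reactants: 8 triethyl[(4-methylpent-1-yn-3-yl)oxy]silane
Product: 11 triethyl{[4-methyl-1-(triisopropylsilyloxy)pent-1-yn-3-yl]oxy}silane (racemic), via lithium acetylide 9 (not isolated), via lithium ynolate 10 (not isolated)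
Conditions: LiN(SiMe3)2 (2.1 equiv), THF, −78 °C; t-BuOOH, −78 to 0 °C; i-Pr3SiOTf, −78 to 0 °C
Reagents that add atoms: tert-butyl hydroperoxide, CC(C)(C)OO; triisopropylsilyl trifluoromethanesulfonate, CC(C)[Si](OS(=O)(=O)C(F)(F)F)(C(C)C)C(C)C
Why: The same Julia acetylide oxidation and O-silylation as in step 2 should apply, the silyloxide on the neighbouring carbon being too poor a leaving group to be expelled from the ynolate at these temperatures.

**Step 5**
Reactants: 12 2,4-dimethoxytoluene
Product: 13 1,5-dimethoxy-2-methylcyclohexa-1,4-diene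
Conditions: Li, liquid NH3, THF, t-BuOH, −78 to −33 °C; NH4Cl
Reagents that add atoms: none
Why: Birch reduction of a resorcinol dimethyl ether places both methoxy groups and the methyl group on the remaining double bonds, so the CH2 between the two enol ether carbons and the CH2 para to it are the reduced positions.

**Step 6**
Reactants: 13 1,5-dimethoxy-2-methylcyclohexa-1,4-diene; 14 N-methoxy-N,2-dimethylpropanamide (Weinreb amide of isobutyric acid)
Product: 16 1-(2,6-dimethoxy-3-methylcyclohexa-2,5-dien-1-yl)-2-methylpropan-1-one (racemic), via lithiated diene 15 (not isolated)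
Conditions: t-BuLi, THF, −78 °C; then 14, −78 to 0 °C; pH 7 buffer
Reagents that add atoms: none
Why: Deprotonation of the CH2 flanked by the two enol ether carbons (Piers-type metalation of 1,5-dimethoxycyclohexa-1,4-dienes) and acylation of the organolithium by a Weinreb amide should give the ketone, the chelated adduct preventing over-addition and enolisation until work-up.

**Step 7**
Reactants: 16 1-(2,6-dimethoxy-3-methylcyclohexa-2,5-dien-1-yl)-2-methylpropan-1-one; 1 prenyl bromide
Product: 18 1-[2,6-dimethoxy-3-methyl-1-(3-methylbut-2-en-1-yl)cyclohexa-2,5-dien-1-yl]-2-methylpropan-1-one (racemic), via lithium enolate 17 (not isolated)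
Conditions: LiN(SiMe3)2, THF, −78 °C; then 1, −78 to 0 °C
Reagents that add atoms: none
Why: C-alkylation of the cross-conjugated lithium dienolate at its central carbon, the mode known from Birch reductive alkylations, should build the quaternary carbon, as a racemate because the two faces are not distinguished.

**Step 8**
Reactants: 18 racemic prenylated ketone
Product: 19 3,5-dimethoxy-2-methyl-4-(3-methylbut-2-en-1-yl)-4-(2-methylpropanoyl)cyclohexa-2,5-dien-1-one (racemic)
Conditions: t-BuOOH (in decane), (C5H5NH)2Cr2O7 (pyridinium dichromate, 20 mol %), Celite, benzene, rt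
Reagents that add atoms: tert-butyl hydroperoxide, CC(C)(C)OO
Why: Bis-allylic oxidation of a Birch-type 1,4-diene to the cross-conjugated 2,5-cyclohexadienone with t-BuOOH and a hexavalent chromium catalyst should take place at the ring CH2, which lies between two enol ether double bonds and is far more reactive than the allylic positions of the prenyl group.

**Step 9**
Reactants: 19 racemic dienone
Product: 20 (R)-3,5-dimethoxy-2-methyl-4-(3-methylbut-2-en-1-yl)-4-(2-methylpropanoyl)cyclohexa-2,5-dien-1-one
Conditions: preparative supercritical-fluid chromatography, amylose tris(3,5-dimethylphenylcarbamate) phase, CO2/i-PrOH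
Reagents that add atoms: none
Why: Resolution by chromatography on a chiral stationary phase is chosen because the two ring arms at the quaternary carbon differ only by a remote methyl group, and the (R)-enantiomer, to be identified by anomalous-dispersion X-ray analysis of iodide 21, is carried on.

**Step 10**
Reactants: 20 (R)-dienone
Product: 21 (S)-2-iodo-3,5-dimethoxy-6-methyl-4-(3-methylbut-2-en-1-yl)-4-(2-methylpropanoyl)cyclohexa-2,5-dien-1-one
Conditions: N-iodosuccinimide, MeCN, 0 °C to rt, dark
Reagents that add atoms: N-iodosuccinimide, O=C1CCC(=O)N1I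
Why: Electrophilic α-iodination of a vinylogous ester should occur at the only vinylic C–H, the enol ether carbon being more nucleophilic than the isolated prenyl double bond (the descriptor changes from R to S only because iodine raises the priority of that arm).

**Step 11**
Reactants: 21 (S)-iodo dienone; 22 (3-ethoxy-3-oxopropyl)zinc bromide (BrZnCH2CH2CO2Et, THF solution)
Product: 23 ethyl 3-(ring B unit)propanoate
Conditions: Pd(OAc)2 (5 mol %), SPhos (2-dicyclohexylphosphino-2′,6′-dimethoxybiphenyl, 10 mol %), THF, rt to 45 °C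
Reagents that add atoms: none
Why: Negishi coupling of an α-iodo enone with a zinc homoenolate, run on zerovalent palladium formed in situ, should join the three-carbon chain to ring B, the ester-chelated alkylzinc being slow to lose a β-hydride.

**Step 12**
Reactants: 23 ethyl 3-(ring B unit)propanoate
Product: 24 3-(ring B unit)propanoic acid
Conditions: LiOH, THF/H2O, 0 °C; then cold 1 M HCl to pH 4
Reagents that add atoms: lithium hydroxide, [Li+].[OH-]
Why: Saponification of the unhindered ethyl ester at 0 °C should leave the vinylogous methyl esters and the hindered ketone on the quaternary carbon untouched.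

**Step 13**
Reactants: 24 3-(ring B unit)propanoic acid; 6 triisopropyl[(5-methylhex-4-en-1-yn-1-yl)oxy]silane
Product: 27 4-[(ring B unit)methyl]-2-(3-methylbut-2-en-1-yl)-3-(triisopropylsilyloxy)cyclobut-2-en-1-one (both C4 epimers), via acid chloride 25 (not isolated), via ketene 26 (not isolated)
Conditions: 1-chloro-N,N,2-trimethylprop-1-en-1-amine, CH2Cl2, 0 °C to rt; then 6 (2 equiv), Et3N (slow addition), CH2Cl2, rt
Reagents that add atoms: none
Why: Neutral acid chloride formation with an α-chloroenamine, dehydrochlorination to the aldoketene and ketene–ynol ether [2+2] cycloaddition should give the cyclobutenone, the nucleophilic prenyl-bearing alkyne carbon bonding to the ketene carbonyl carbon so that the siloxy group lands on C3 and the bridge CH2 on C4, whose configuration is uncontrolled and irrelevant.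

**Step 14**
Reactants: 27 4-[(ring B unit)methyl]-2-(3-methylbut-2-en-1-yl)-3-(triisopropylsilyloxy)cyclobut-2-en-1-one; 11 triethyl{[4-methyl-1-(triisopropylsilyloxy)pent-1-yn-3-yl]oxy}silane
Product: 32 2-[(ring B unit)methyl]-6-[2-methyl-1-(triethylsilyloxy)propyl]-4-(3-methylbut-2-en-1-yl)-3,5-bis(triisopropylsilyloxy)phenol (both carbinol epimers), via vinylketene 28 (not isolated), via 2-vinylcyclobutenone 29 (not isolated), via dienylketene 30 (not isolated), via cyclohexa-2,4-dienone 31 (not isolated)
Conditions: 11 (1.5 equiv), degassed toluene, 85 °C, sealed tube, Ar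
Reagents that add atoms: none
Why: Heating 27 should open the four-membered ring in a four-electron electrocyclic step to vinylketene 28, whose ketene C=C adds across the triple bond of 11 in a [2+2] cycloaddition to give 29; a second four-electron opening gives dienylketene 30, which closes ring A by a six-electron disrotatory electrocyclisation between the ketene carbon and the former C4, and cyclohexadienone 31 tautomerises to phenol 32. The closest known reaction type is the thermal benzannulation of cyclobutenones with siloxyalkynes to resorcinol monosilyl ethers (Danheiser benzannulation in its siloxyalkyne form), extended here to a phloroglucinol by the 3-siloxy group of 27. No lasting stereocentre is created: C4 of 27 is lost in the first ring opening, the quaternary carbon of 29 in the second, the sp3 carbon of 31 on tautomerisation and the carbinol centre in step 16, while the ring B quaternary carbon is remote and has no pathway for epimerisation under neutral heating. The selectivity needed is the orientation of the alkyne in the [2+2] step, and the siloxy group secures it by making the carbinol-bearing alkyne carbon the nucleophile toward the ketene carbonyl carbon, so the three oxygens come out 1,3,5. An exchange among the three carbon substituents would be harmless, because they occupy equivalent positions once all three oxygens are free. The absence of acid, base and metal should spare the prenyl groups, the enol ethers and the methylene bridge.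

**Step 15**
Reactants: 32 ring A phenol with benzylic triethylsilyl ether
Product: 33 2-[(ring B unit)methyl]-6-(1-hydroxy-2-methylpropyl)-4-(3-methylbut-2-en-1-yl)-3,5-bis(triisopropylsilyloxy)phenol (both carbinol epimers)
Conditions: HF·pyridine, pyridine, THF, 0 °C
Reagents that add atoms: none
Why: Selective desilylation with buffered HF·pyridine should cleave the secondary alkyl triethylsilyl ether much faster than the aryl triisopropylsilyl ethers, and the crude alcohol is oxidised at once to limit ionisation at the electron-rich benzylic position.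

**Step 16**
Reactants: 33 benzylic alcohol
Product: 34 1-{2-hydroxy-3-[(ring B unit)methyl]-5-(3-methylbut-2-en-1-yl)-4,6-bis(triisopropylsilyloxy)phenyl}-2-methylpropan-1-one
Conditions: Dess–Martin periodinane, NaHCO3, CH2Cl2, 0 °C
Reagents that add atoms: none
Why: Dess–Martin oxidation of a benzylic secondary alcohol under buffered, non-ionising conditions should give the aryl ketone and erase the carbinol centre, the hindered phenol being unable to give a quinone because the three ring oxygens are mutually meta.

**Step 17**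
Reactants: 34 aryl ketone with two aryl silyl ethers
Product: 35 1-{2,4,6-trihydroxy-3-[(ring B unit)methyl]-5-(3-methylbut-2-en-1-yl)phenyl}-2-methylpropan-1-one
Conditions: Bu4NF, AcOH (1:1), THF, 0 °C
Reagents that add atoms: none
Why: Fluoride cleavage of aryl silyl ethers is fast at 0 °C, and buffering with AcOH should keep the medium too weakly basic to attack the acyl group on the ring B quaternary carbon.

**Step 18**
Reactants: 35 acylphloroglucinol with ring B as its dimethyl ether
Product: 36 target, (4S)-3,5-dihydroxy-6-methyl-4-(3-methylbut-2-en-1-yl)-4-(2-methylpropanoyl)-2-{[2,4,6-trihydroxy-3-(3-methylbut-2-en-1-yl)-5-(2-methylpropanoyl)phenyl]methyl}cyclohexa-2,5-dien-1-one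
Conditions: LiCl, DMSO, 120 °C; then cold dilute HCl to pH 4
Reagents that add atoms: none
Why: SN2 demethylation of the two vinylogous methyl esters by chloride in a dipolar aprotic solvent (Krapcho-type dealkylation, established for prenylated acylphloroglucinol enol ethers) should free the trione without the acid that would cyclise the prenyl groups onto neighbouring hydroxyls.

**Compound list**
1 | prenyl bromide (1-bromo-3-methylbut-2-ene) | CC(C)=CCBr | starting material
2 | ethynylmagnesium bromide | C#C[Mg]Br | starting material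
3 | 5-methylhex-4-en-1-yne | CC(C)=CCC#C | intermediate
4 | (5-methylhex-4-en-1-yn-1-yl)lithium | [Li]C#CCC=C(C)C | intermediate (not isolated)
5 | lithium 5-methylhex-4-en-1-yn-1-olate | [Li]OC#CCC=C(C)C | intermediate (not isolated)
6 | triisopropyl[(5-methylhex-4-en-1-yn-1-yl)oxy]silane | CC(C)=CCC#CO[Si](C(C)C)(C(C)C)C(C)C | intermediate
7 | 4-methylpent-1-yn-3-ol, racemic | CC(C)C(O)C#C | starting material
8 | triethyl[(4-methylpent-1-yn-3-yl)oxy]silane, racemic | CC(C)C(O[Si](CC)(CC)CC)C#C | intermediate
9 | [4-methyl-3-(triethylsilyloxy)pent-1-yn-1-yl]lithium | [Li]C#CC(O[Si](CC)(CC)CC)C(C)C | intermediate (not isolated)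
10 | lithium 4-methyl-3-(triethylsilyloxy)pent-1-yn-1-olate | [Li]OC#CC(O[Si](CC)(CC)CC)C(C)C | intermediate (not isolated)
11 | triethyl{[4-methyl-1-(triisopropylsilyloxy)pent-1-yn-3-yl]oxy}silane, racemic | CC(C)C(O[Si](CC)(CC)CC)C#CO[Si](C(C)C)(C(C)C)C(C)C | intermediate
12 | 2,4-dimethoxytoluene | Cc1ccc(OC)cc1OC | starting material
13 | 1,5-dimethoxy-2-methylcyclohexa-1,4-diene | COC1=C(C)CC=C(OC)C1 | intermediate
14 | N-methoxy-N,2-dimethylpropanamide | CC(C)C(=O)N(C)OC | starting material
15 | (2,6-dimethoxy-3-methylcyclohexa-2,5-dien-1-yl)lithium | [Li]C1C(OC)=C(C)CC=C1OC | intermediate (not isolated)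
16 | 1-(2,6-dimethoxy-3-methylcyclohexa-2,5-dien-1-yl)-2-methylpropan-1-one, racemic | CC(C)C(=O)C1C(OC)=C(C)CC=C1OC | intermediate
17 | lithium enolate of 16 (exocyclic enolate, oxygen on the isobutyryl carbon) | CC(C)C(O[Li])=C1C(OC)=C(C)CC=C1OC | intermediate (not isolated)
18 | 1-[2,6-dimethoxy-3-methyl-1-(3-methylbut-2-en-1-yl)cyclohexa-2,5-dien-1-yl]-2-methylpropan-1-one, racemic | CC(C)C(=O)C1(CC=C(C)C)C(OC)=C(C)CC=C1OC | intermediate
19 | 3,5-dimethoxy-2-methyl-4-(3-methylbut-2-en-1-yl)-4-(2-methylpropanoyl)cyclohexa-2,5-dien-1-one, racemic | O=C1C=C(OC)C(CC=C(C)C)(C(=O)C(C)C)C(OC)=C1C | intermediate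
20 | (R)-3,5-dimethoxy-2-methyl-4-(3-methylbut-2-en-1-yl)-4-(2-methylpropanoyl)cyclohexa-2,5-dien-1-one | O=C1C=C(OC)[C@@](CC=C(C)C)(C(=O)C(C)C)C(OC)=C1C | intermediate
21 | (S)-2-iodo-3,5-dimethoxy-6-methyl-4-(3-methylbut-2-en-1-yl)-4-(2-methylpropanoyl)cyclohexa-2,5-dien-1-one | O=C1C(I)=C(OC)[C@@](CC=C(C)C)(C(=O)C(C)C)C(OC)=C1C | intermediate
22 | (3-ethoxy-3-oxopropyl)zinc bromide | CCOC(=O)CC[Zn]Br | starting material
23 | ethyl 3-(ring B unit)propanoate | CCOC(=O)CCC1=C(OC)[C@@](CC=C(C)C)(C(=O)C(C)C)C(OC)=C(C)C1=O | intermediate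
24 | 3-(ring B unit)propanoic acid | OC(=O)CCC1=C(OC)[C@@](CC=C(C)C)(C(=O)C(C)C)C(OC)=C(C)C1=O | intermediate
25 | 3-(ring B unit)propanoyl chloride | ClC(=O)CCC1=C(OC)[C@@](CC=C(C)C)(C(=O)C(C)C)C(OC)=C(C)C1=O | intermediate (not isolated)
26 | 3-(ring B unit)prop-1-en-1-one (aldoketene) | O=C=CCC1=C(OC)[C@@](CC=C(C)C)(C(=O)C(C)C)C(OC)=C(C)C1=O | intermediate (not isolated)
27 | 4-[(ring B unit)methyl]-2-(3-methylbut-2-en-1-yl)-3-(triisopropylsilyloxy)cyclobut-2-en-1-one, both C4 epimers | O=C1C(CC=C(C)C)=C(O[Si](C(C)C)(C(C)C)C(C)C)C1CC2=C(OC)[C@@](CC=C(C)C)(C(=O)C(C)C)C(OC)=C(C)C2=O | intermediate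
28 | vinylketene from ring opening of 27 (bridge CH2 trans to the ketene carbon) | O=C=C(CC=C(C)C)/C(O[Si](C(C)C)(C(C)C)C(C)C)=C/CC2=C(OC)[C@@](CC=C(C)C)(C(=O)C(C)C)C(OC)=C(C)C2=O | intermediate (not isolated)
29 | 2-vinylcyclobutenone from [2+2] addition of 28 and 11 (ring carbons: C=O, carbinol-bearing carbon, siloxy carbon, quaternary carbon with prenyl and siloxyvinyl) | O=C1C(C(O[Si](CC)(CC)CC)C(C)C)=C(O[Si](C(C)C)(C(C)C)C(C)C)C1(CC=C(C)C)/C(O[Si](C(C)C)(C(C)C)C(C)C)=C/CC2=C(OC)[C@@](CC=C(C)C)(C(=O)C(C)C)C(OC)=C(C)C2=O | intermediate (not isolated)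
30 | dienylketene from ring opening of 29 | O=C=C(C(O[Si](CC)(CC)CC)C(C)C)/C(O[Si](C(C)C)(C(C)C)C(C)C)=C(CC=C(C)C)\C(O[Si](C(C)C)(C(C)C)C(C)C)=C\CC2=C(OC)[C@@](CC=C(C)C)(C(=O)C(C)C)C(OC)=C(C)C2=O | intermediate (not isolated)
31 | cyclohexa-2,4-dienone keto tautomer of 32 | O=C1C(C(O[Si](CC)(CC)CC)C(C)C)=C(O[Si](C(C)C)(C(C)C)C(C)C)C(CC=C(C)C)=C(O[Si](C(C)C)(C(C)C)C(C)C)C1CC2=C(OC)[C@@](CC=C(C)C)(C(=O)C(C)C)C(OC)=C(C)C2=O | intermediate (not isolated)
32 | 2-[(ring B unit)methyl]-6-[2-methyl-1-(triethylsilyloxy)propyl]-4-(3-methylbut-2-en-1-yl)-3,5-bis(triisopropylsilyloxy)phenol, both carbinol epimers | CC(C)C(O[Si](CC)(CC)CC)c1c(O)c(CC2=C(OC)[C@@](CC=C(C)C)(C(=O)C(C)C)C(OC)=C(C)C2=O)c(O[Si](C(C)C)(C(C)C)C(C)C)c(CC=C(C)C)c1O[Si](C(C)C)(C(C)C)C(C)C | intermediate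
33 | 2-[(ring B unit)methyl]-6-(1-hydroxy-2-methylpropyl)-4-(3-methylbut-2-en-1-yl)-3,5-bis(triisopropylsilyloxy)phenol, both carbinol epimers | CC(C)C(O)c1c(O)c(CC2=C(OC)[C@@](CC=C(C)C)(C(=O)C(C)C)C(OC)=C(C)C2=O)c(O[Si](C(C)C)(C(C)C)C(C)C)c(CC=C(C)C)c1O[Si](C(C)C)(C(C)C)C(C)C | intermediate
34 | 1-{2-hydroxy-3-[(ring B unit)methyl]-5-(3-methylbut-2-en-1-yl)-4,6-bis(triisopropylsilyloxy)phenyl}-2-methylpropan-1-one | CC(C)C(=O)c1c(O)c(CC2=C(OC)[C@@](CC=C(C)C)(C(=O)C(C)C)C(OC)=C(C)C2=O)c(O[Si](C(C)C)(C(C)C)C(C)C)c(CC=C(C)C)c1O[Si](C(C)C)(C(C)C)C(C)C | intermediate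
35 | 1-{2,4,6-trihydroxy-3-[(ring B unit)methyl]-5-(3-methylbut-2-en-1-yl)phenyl}-2-methylpropan-1-one | CC(C)C(=O)c1c(O)c(CC2=C(OC)[C@@](CC=C(C)C)(C(=O)C(C)C)C(OC)=C(C)C2=O)c(O)c(CC=C(C)C)c1O | intermediate
36 | (4S)-3,5-dihydroxy-6-methyl-4-(3-methylbut-2-en-1-yl)-4-(2-methylpropanoyl)-2-{[2,4,6-trihydroxy-3-(3-methylbut-2-en-1-yl)-5-(2-methylpropanoyl)phenyl]methyl}cyclohexa-2,5-dien-1-one | CC(C)=CCc1c(O)c(CC2=C(O)[C@@](CC=C(C)C)(C(=O)C(C)C)C(O)=C(C)C2=O)c(O)c(C(=O)C(C)C)c1O | target

**Totals**
Total step count: 18.
Longest linear sequence: 14 steps (steps 5 to 18, from 2,4-dimethoxytoluene).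

**Steps most likely to fail**

1. Step 14 (benzannulation). What may go wrong: capture of the crowded vinylketene by the α-branched siloxyalkyne may be too slow, so that ketene oligomerisation, silyl migration or thermal loss of silanol from the benzylic ether takes over. Fallback, setting out from acid 24 and returning to the route at triol 35: the roles of the two alkynes are exchanged. Ketene 26 is generated from 24 as in step 13 but trapped with the branched alkyne 11, which now meets an unhindered ketene, to give the carbinol-substituted cyclobutenone F1. Heating F1 with the unbranched alkyne 6 should give the isomeric phenol F2, in which the free hydroxyl lies between prenyl and bridge and the carbinol between the two siloxy groups. Buffered HF·pyridine then gives the benzylic alcohol F3, Dess–Martin oxidation the aryl ketone F4, and Bu4NF/AcOH gives 35, because the three carbon substituents of a phloroglucinol occupy equivalent positions once all three oxygens are free.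

2. Step 18 (double demethylation). What may go wrong: the second methyl enol ether may resist chloride at a temperature at which the free phloroglucinol ring promotes retro-Michael scission and scrambling at the methylene bridge. Fallback, setting out from ketone 34 and returning at target 36: order and reagent are both changed. Compound 34, with ring A still silylated, is treated with Me3SiI (from Me3SiCl and NaI) and 2,6-lutidine in MeCN at 0 °C, a silyl-assisted dealkylation of vinylogous esters that runs cold, to give after aqueous work-up the ring B trione F5. Bu4NF/AcOH then removes the two aryl silyl groups to give 36.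

3. Step 16 (carbinol oxidation). What may go wrong: ionisation of the ortho-hydroxybenzylic alcohol to an ortho-quinone methide, or attack of the iodine oxidant on the free phenol, may compete with oxidation of the hindered carbinol. Fallback, setting out from phenol 32 and returning at triol 35: the phenol is capped first. t-BuMe2SiOTf and 2,6-lutidine give the aryl tert-butyldimethylsilyl ether F6, buffered HF·pyridine removes only the alkyl triethylsilyl group to give alcohol F7, Dess–Martin oxidation gives ketone F8, and Bu4NF/AcOH cleaves all three aryl silyl ethers to give 35.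

**Further compounds**
F1 | step 14 | 2-[2-methyl-1-(triethylsilyloxy)propyl]-4-[(ring B unit)methyl]-3-(triisopropylsilyloxy)cyclobut-2-en-1-one, epimers at C4 and carbinol | O=C1C(C(O[Si](CC)(CC)CC)C(C)C)=C(O[Si](C(C)C)(C(C)C)C(C)C)C1CC2=C(OC)[C@@](CC=C(C)C)(C(=O)C(C)C)C(OC)=C(C)C2=O
F2 | step 14 | 2-[(ring B unit)methyl]-4-[2-methyl-1-(triethylsilyloxy)propyl]-6-(3-methylbut-2-en-1-yl)-3,5-bis(triisopropylsilyloxy)phenol | CC(C)C(O[Si](CC)(CC)CC)c1c(O[Si](C(C)C)(C(C)C)C(C)C)c(CC=C(C)C)c(O)c(CC2=C(OC)[C@@](CC=C(C)C)(C(=O)C(C)C)C(OC)=C(C)C2=O)c1O[Si](C(C)C)(C(C)C)C(C)C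
F3 | step 14 | 2-[(ring B unit)methyl]-4-(1-hydroxy-2-methylpropyl)-6-(3-methylbut-2-en-1-yl)-3,5-bis(triisopropylsilyloxy)phenol | CC(C)C(O)c1c(O[Si](C(C)C)(C(C)C)C(C)C)c(CC=C(C)C)c(O)c(CC2=C(OC)[C@@](CC=C(C)C)(C(=O)C(C)C)C(OC)=C(C)C2=O)c1O[Si](C(C)C)(C(C)C)C(C)C
F4 | step 14 | 1-{4-hydroxy-3-[(ring B unit)methyl]-5-(3-methylbut-2-en-1-yl)-2,6-bis(triisopropylsilyloxy)phenyl}-2-methylpropan-1-one | CC(C)C(=O)c1c(O[Si](C(C)C)(C(C)C)C(C)C)c(CC=C(C)C)c(O)c(CC2=C(OC)[C@@](CC=C(C)C)(C(=O)C(C)C)C(OC)=C(C)C2=O)c1O[Si](C(C)C)(C(C)C)C(C)C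
F5 | step 18 | bis(triisopropylsilyl) ether of the target at the two ring A oxygens that flank the prenyl group (ring B as free trione enol) | CC(C)C(=O)c1c(O)c(CC2=C(O)[C@@](CC=C(C)C)(C(=O)C(C)C)C(O)=C(C)C2=O)c(O[Si](C(C)C)(C(C)C)C(C)C)c(CC=C(C)C)c1O[Si](C(C)C)(C(C)C)C(C)C
F6 | step 16 | tert-butyldimethylsilyl ether of phenol 32 | CC(C)C(O[Si](CC)(CC)CC)c1c(O[Si](C)(C)C(C)(C)C)c(CC2=C(OC)[C@@](CC=C(C)C)(C(=O)C(C)C)C(OC)=C(C)C2=O)c(O[Si](C(C)C)(C(C)C)C(C)C)c(CC=C(C)C)c1O[Si](C(C)C)(C(C)C)C(C)C
F7 | step 16 | benzylic alcohol from F6 (aryl tert-butyldimethylsilyl and two aryl triisopropylsilyl ethers kept) | CC(C)C(O)c1c(O[Si](C)(C)C(C)(C)C)c(CC2=C(OC)[C@@](CC=C(C)C)(C(=O)C(C)C)C(OC)=C(C)C2=O)c(O[Si](C(C)C)(C(C)C)C(C)C)c(CC=C(C)C)c1O[Si](C(C)C)(C(C)C)C(C)C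
F8 | step 16 | aryl isopropyl ketone from F7 (tert-butyldimethylsilyl ether of 34) | CC(C)C(=O)c1c(O[Si](C)(C)C(C)(C)C)c(CC2=C(OC)[C@@](CC=C(C)C)(C(=O)C(C)C)C(OC)=C(C)C2=O)c(O[Si](C(C)C)(C(C)C)C(C)C)c(CC=C(C)C)c1O[Si](C(C)C)(C(C)C)C(C)C
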